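**Retrosynthetic overview** (target numbering: C1 = ring C=O, C2 carries the C7H2–O group, C3 = CH, C4 O-tigloyl, C5 isopropyl, C6 OH)
Target ⇐ selective tigloylation of C7–OH ⇐ Stille hydroxymethylation of a 2-bromo-enone ⇐ allylic oxidation at C1 of a 2-bromocyclohex-2-ene-1,6-cis-diol that is held as a cyclic carbonate.
Key disconnection: cyclohexene ring ⇐ cyclopentene + CBr2. Ag(I)-triggered electrocyclic opening of a 6,6-dibromobicyclo[3.1.0]hexane inserts C2 between C1 and C3 (ring expansion 5 → 6), and the Boc group on the C6 oxygen captures the allyl cation at C1.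
Enabling feature: C2 of the six-membered ring is a substituted sp2 carbon flanked by oxygenated C1 and by C3–H (a 2-substituted allyl unit O–C1–C2(X)=C3), and C1 has the oxygen-bearing neighbour C6. The stereotriad C4–C5–C6 lies on the far side of the ring and is not touched by the expansion.
The cyclopentene (C1, C3–C6) with its O/iPr/O triad comes from dearomatisation of a furan: Piancatelli rearrangement of the carbinol from furfural and iPrMgCl sets C5/C6 trans, a lipase resolution supplies the absolute configuration, and CBS reduction sets C4.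
Order of ring formation: furan → cyclopentenone (4π electrocyclisation) → bicyclo[3.1.0]hexane ([2+1]) → cyclohexene (ring expansion, fused to a temporary cyclic carbonate that is cleaved in step 11).

Key step: step 8

Assumption: in step 3 the lipase is taken to acylate the (4R,5S)-alcohol faster, as the empirical size rule for lipases (Kazlauskas' rule) predicts when C5 with its isopropyl group is the large and the vinylic C3 the medium substituent; the wanted (4S,5R)-alcohol is then the unreacted one.

Step 1
Reactants: 1 furfural; 2 isopropylmagnesium chloride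
Product: 3 rac-1-(furan-2-yl)-2-methylpropan-1-ol
Conditions: iPrMgCl (1.1 equiv), THF, 0 °C; aq NH4Cl
Reagents that add atoms: none
Why: Grignard 1,2-addition to a non-enolisable heteroaryl aldehyde; the new carbinol centre is racemic and irrelevant because it becomes a cationic terminus in step 2.

Step 2
Reactants: 3 rac-1-(furan-2-yl)-2-methylpropan-1-ol
Product: 5 rac-(4S*,5R*)-4-hydroxy-5-isopropylcyclopent-2-en-1-one, via dihydrofuranol hemiacetal 4 (not isolated)
Conditions: ZnCl2 (2 equiv), dioxane/H2O (1:1), pH ca. 6, reflux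
Reagents that add atoms: water O
Why: Piancatelli rearrangement: ionisation of the furylcarbinol, addition of water at C5 of the furan, ring opening to a 1,4-dihydroxypentadienyl cation and conrotatory 4π electrocyclisation (Nazarov-type), whose out,out geometry should place the new hydroxyl and the isopropyl group trans.

Step 3
Reactants: 5 rac-(4S*,5R*)-4-hydroxy-5-isopropylcyclopent-2-en-1-one
Product: 6 (4S,5R)-4-hydroxy-5-isopropylcyclopent-2-en-1-one
Conditions: immobilised lipase PS (Burkholderia cepacia), vinyl acetate (3 equiv), MTBE, 30 °C, run to just past half conversion; chromatography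
Reagents that add atoms: none
Why: Lipase-catalysed kinetic resolution by enantioselective transesterification should acetylate the (4R,5S)-enantiomer and leave the wanted (4S,5R)-alcohol, which is the only externally introduced chirality of the route.

Step 4
Reactants: 6 (4S,5R)-4-hydroxy-5-isopropylcyclopent-2-en-1-one
Product: 7 tert-butyl (1S,5R)-5-isopropyl-4-oxocyclopent-2-en-1-yl carbonate
Conditions: Boc2O (1.3 equiv), Et3N (1.2 equiv), DMAP (5 mol %), CH2Cl2, 0 °C
Reagents that add atoms: di-tert-butyl dicarbonate CC(C)(C)OC(=O)OC(=O)OC(C)(C)C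
Why: DMAP-catalysed O-acylation at 0 °C is mild enough to avoid β-elimination or double-bond migration of the 4-hydroxycyclopentenone and installs the carbonate that later serves as the internal nucleophile.

Step 5
Reactants: 7 tert-butyl (1S,5R)-5-isopropyl-4-oxocyclopent-2-en-1-yl carbonate
Product: 8 tert-butyl (1S,4S,5S)-4-hydroxy-5-isopropylcyclopent-2-en-1-yl carbonate
Conditions: 2-methyl-CBS-oxazaborolidine (15 mol %, enantiomer matched to 7), catecholborane (1.5 equiv), toluene, −78 °C; MeOH, then pH 9 buffer wash
Reagents that add atoms: none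
Why: Corey–Bakshi–Shibata 1,2-reduction of the enone, in which the matched catalyst (enone π-side as the large group) and the substrate (attack anti to the adjacent isopropyl) should both deliver hydride to the face opposite isopropyl, giving the carbinol cis to isopropyl and 1,3-trans to the carbonate.

Step 6
Reactants: 8 tert-butyl (1S,4S,5S)-4-hydroxy-5-isopropylcyclopent-2-en-1-yl carbonate
Product: 9 tert-butyl (1S,4S,5R)-4-[(tert-butyldimethylsilyl)oxy]-5-isopropylcyclopent-2-en-1-yl carbonate
Conditions: TBSCl (1.5 equiv), imidazole (3 equiv), DMAP (cat.), DMF, 35 °C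
Reagents that add atoms: tert-butyldimethylsilyl chloride CC(C)(C)[Si](C)(C)Cl
Why: Standard silylation of the hindered allylic alcohol places a base-stable, non-participating ether on the oxygen that will become the C4 ester oxygen.

Step 7
Reactants: 9 tert-butyl (1S,4S,5R)-4-[(tert-butyldimethylsilyl)oxy]-5-isopropylcyclopent-2-en-1-yl carbonate; 10 bromoform
Product: 12 tert-butyl (1S,2R,3R,4R,5R)-6,6-dibromo-4-[(tert-butyldimethylsilyl)oxy]-3-isopropylbicyclo[3.1.0]hexan-2-yl carbonate, via dibromocarbene 11 (not isolated)
Conditions: CHBr3 (5 equiv), 50 % aq NaOH, BnEt3NCl (10 mol %), CH2Cl2, 0 °C → rt, vigorous stirring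
Reagents that add atoms: none
Why: Phase-transfer dibromocyclopropanation (α-elimination from bromoform, then [2+1] addition of singlet CBr2 to the cis-alkene) is expected anti to the silyloxy and isopropyl groups, but the face is of no consequence because both cyclopropane diastereomers give the same cation in step 8, and the two-phase medium should spare the tert-butyl carbonate and the silyl ether.

Step 8
Reactants: 12 tert-butyl (1S,2R,3R,4R,5R)-6,6-dibromo-4-[(tert-butyldimethylsilyl)oxy]-3-isopropylbicyclo[3.1.0]hexan-2-yl carbonate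
Product: 15 (3aR,4R,5R,7aR)-7-bromo-5-[(tert-butyldimethylsilyl)oxy]-4-isopropyl-3a,4,5,7a-tetrahydro-1,3-benzodioxol-2-one, via 2-bromocyclohexenyl cation 13 (not isolated), via dioxolan-2-ylium ion 14 (not isolated)
Conditions: AgOTf (1.5 equiv), 2,6-di-tert-butyl-4-methylpyridine (2 equiv), CH2Cl2, 0 °C → rt, dark
Reagents that add atoms: none
Why: Ag(I) pulls off the endo bromide of 12 while the C1–C5 bond of the cyclopropane opens in the disrotatory 2π-electrocyclic sense required by the Woodward–Hoffmann–DePuy rule, so that the five-membered ring expands by the carbene carbon to the 2-bromocyclohexenyl cation 13. The closest known reaction type is the silver-promoted electrocyclic ring opening of ring-fused gem-dibromocyclopropanes with trapping of the allyl cation by a tethered or external O-nucleophile, and capture by a neighbouring tert-butyl carbonate with loss of isobutene is the carbonate counterpart of acyloxonium participation. The six-membered carbocycle is not closed but arises by cleavage of the zero-atom bridge of the bicyclo[3.1.0]hexane, whereas the carbonate ring closes in a 5-exo mode by attack of the carbonyl oxygen on the adjacent cation terminus to give 14, which collapses to 15. The only new stereocentre, the carbinol carbon C7a, is set by the tether, because the five-membered ring can only be cis-fused, and it is erased on oxidation in step 12; the three stereocentres carried in from 12 are not touched. The selectivity needed is regiochemical, between the two termini of an almost symmetrical allyl cation, and it is secured by placing the participating carbonate on the oxygen trans to isopropyl and a non-participating silyl ether on the other oxygen. Both cyclopropane diastereomers converge on the same cation, and the hindered pyridine should keep the silyl ether and the carbonate safe from triflic acid.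

Step 9
Reactants: 15 (3aR,4R,5R,7aR)-7-bromo-5-[(tert-butyldimethylsilyl)oxy]-4-isopropyl-3a,4,5,7a-tetrahydro-1,3-benzodioxol-2-one
Product: 16 (3aR,4S,5R,7aR)-7-bromo-5-hydroxy-4-isopropyl-3a,4,5,7a-tetrahydro-1,3-benzodioxol-2-one
Conditions: HF·pyridine, pyridine/THF, 0 °C → rt
Reagents that add atoms: none
Why: Fluoride-mediated desilylation under buffered conditions should free the hydroxyl cis to isopropyl without touching the cyclic carbonate or the vinylic bromide.

Step 10
Reactants: 16 (3aR,4S,5R,7aR)-7-bromo-5-hydroxy-4-isopropyl-3a,4,5,7a-tetrahydro-1,3-benzodioxol-2-one; 17 tigloyl chloride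
Product: 18 (3aR,4S,5R,7aR)-7-bromo-4-isopropyl-2-oxo-3a,4,5,7a-tetrahydro-1,3-benzodioxol-5-yl (2E)-2-methylbut-2-enoate
Conditions: tigloyl chloride (2 equiv), pyridine (4 equiv), DMAP (0.2 equiv), CH2Cl2, 0 °C → rt
Reagents that add atoms: none
Why: DMAP-catalysed acylation with the acid chloride esterifies the single free hydroxyl while the other two ring oxygens are locked in the carbonate, and the thermodynamically preferred E (tigloyl) geometry is kept.

Step 11
Reactants: 18 (3aR,4S,5R,7aR)-7-bromo-4-isopropyl-2-oxo-3a,4,5,7a-tetrahydro-1,3-benzodioxol-5-yl (2E)-2-methylbut-2-enoate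
Product: 19 (1R,4R,5R,6R)-3-bromo-4,5-dihydroxy-6-isopropylcyclohex-2-en-1-yl (2E)-2-methylbut-2-enoate
Conditions: K2CO3 (0.3 equiv), MeOH, 0 °C, monitored closely; aq NH4Cl
Reagents that add atoms: none
Why: Base-catalysed methanolysis (transesterification) of the strained five-membered cyclic carbonate, which is far more electrophilic than the hindered α-branched conjugated tiglate, should free the cis-diol.

Step 12
Reactants: 19 (1R,4R,5R,6R)-3-bromo-4,5-dihydroxy-6-isopropylcyclohex-2-en-1-yl (2E)-2-methylbut-2-enoate
Product: 20 (1R,5R,6R)-3-bromo-5-hydroxy-6-isopropyl-4-oxocyclohex-2-en-1-yl (2E)-2-methylbut-2-enoate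
Conditions: activated MnO2 (15 equiv), CH2Cl2, rt
Reagents that add atoms: none
Why: Chemoselective MnO2 oxidation of an allylic alcohol in the presence of a saturated secondary alcohol should turn the carbinol made in step 8 into the enone carbonyl and leave the hydroxyl trans to isopropyl untouched under neutral conditions that do not epimerise the α-ketol.

Step 13
Reactants: 20 (1R,5R,6R)-3-bromo-5-hydroxy-6-isopropyl-4-oxocyclohex-2-en-1-yl (2E)-2-methylbut-2-enoate; 21 (tributylstannyl)methanol
Product: 22 (1S,5R,6R)-5-hydroxy-3-(hydroxymethyl)-6-isopropyl-4-oxocyclohex-2-en-1-yl (2E)-2-methylbut-2-enoate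
Conditions: Pd2(dba)3 (5 mol %), AsPh3 (20 mol %), CuI (10 mol %), NMP, 50 °C, degassed
Reagents that add atoms: none
Why: Stille cross-coupling of the α-bromoenone with the hydroxymethyl stannane under ligand- and copper-accelerated neutral conditions should replace bromine by CH2OH at C2 while tolerating the free hydroxyl and the ester.

Step 14
Reactants: 22 (1S,5R,6R)-5-hydroxy-3-(hydroxymethyl)-6-isopropyl-4-oxocyclohex-2-en-1-yl (2E)-2-methylbut-2-enoate; 17 tigloyl chloride
Product: 23 (1S,5R,6R)-5-hydroxy-6-isopropyl-3-({[(2E)-2-methylbut-2-enoyl]oxy}methyl)-4-oxocyclohex-2-en-1-yl (2E)-2-methylbut-2-enoate (target; 4S,5R,6R in the enone numbering of the overview)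
Conditions: tigloyl chloride (1.05 equiv), 2,4,6-collidine (2 equiv), CH2Cl2, −40 → −20 °C
Reagents that add atoms: none
Why: Chemoselective acylation of the primary allylic alcohol over the hindered, hydrogen-bonded secondary α-ketol hydroxyl with one equivalent of acid chloride and a non-nucleophilic pyridine base at low temperature should complete the second tiglate without SN2′ or elimination chemistry.

**Compound list**
1 | furfural (furan-2-carbaldehyde) | O=Cc1ccco1 | starting material
2 | isopropylmagnesium chloride | CC(C)[Mg]Cl | starting material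
3 | rac-1-(furan-2-yl)-2-methylpropan-1-ol (racemic carbinol) | CC(C)C(O)c1ccco1 | intermediate
4 | 5-(2-methylpropylidene)-2,5-dihydrofuran-2-ol (hemiacetal, not isolated) | CC(C)C=C1C=CC(O)O1 | intermediate
5 | rac-(4S*,5R*)-4-hydroxy-5-isopropylcyclopent-2-en-1-one (trans, both enantiomers) | O=C1C=C[C@H](O)[C@H]1C(C)C.O=C1C=C[C@@H](O)[C@@H]1C(C)C | intermediate
6 | (4S,5R)-4-hydroxy-5-isopropylcyclopent-2-en-1-one | O=C1C=C[C@H](O)[C@H]1C(C)C | intermediate
7 | tert-butyl (1S,5R)-5-isopropyl-4-oxocyclopent-2-en-1-yl carbonate | O=C1C=C[C@H](OC(=O)OC(C)(C)C)[C@H]1C(C)C | intermediate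
8 | tert-butyl (1S,4S,5S)-4-hydroxy-5-isopropylcyclopent-2-en-1-yl carbonate (OH cis to isopropyl, carbonate trans) | O[C@H]1C=C[C@H](OC(=O)OC(C)(C)C)[C@H]1C(C)C | intermediate
9 | tert-butyl (1S,4S,5R)-4-[(tert-butyldimethylsilyl)oxy]-5-isopropylcyclopent-2-en-1-yl carbonate | CC(C)(C)[Si](C)(C)O[C@H]1C=C[C@H](OC(=O)OC(C)(C)C)[C@H]1C(C)C | intermediate
10 | bromoform | BrC(Br)Br | starting material
11 | dibromocarbene (not isolated) | Br[C]Br | intermediate
12 | tert-butyl (1S,2R,3R,4R,5R)-6,6-dibromo-4-[(tert-butyldimethylsilyl)oxy]-3-isopropylbicyclo[3.1.0]hexan-2-yl carbonate (cyclopropane anti to OTBS and isopropyl) | CC(C)(C)[Si](C)(C)O[C@H]1[C@H]2[C@H](C2(Br)Br)[C@H](OC(=O)OC(C)(C)C)[C@H]1C(C)C | intermediate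
13 | 2-bromo-6-[(tert-butoxycarbonyl)oxy]-4-[(tert-butyldimethylsilyl)oxy]-5-isopropylcyclohex-2-en-1-ylium (allyl cation, substituent configurations as in 12, not isolated) | CC(C)(C)[Si](C)(C)O[C@H]1C=C(Br)[CH+][C@H](OC(=O)OC(C)(C)C)[C@H]1C(C)C | intermediate
14 | 7-bromo-2-tert-butoxy-5-[(tert-butyldimethylsilyl)oxy]-4-isopropyl-3a,4,5,7a-tetrahydro-1,3-benzodioxol-2-ylium (cis-fused, configurations as in 15, not isolated) | CC(C)(C)[Si](C)(C)O[C@H]1C=C(Br)[C@@H]2O[C+](OC(C)(C)C)O[C@@H]2[C@H]1C(C)C | intermediate
15 | (3aR,4R,5R,7aR)-7-bromo-5-[(tert-butyldimethylsilyl)oxy]-4-isopropyl-3a,4,5,7a-tetrahydro-1,3-benzodioxol-2-one (cis-fused carbonate trans to isopropyl, OTBS cis to isopropyl) | CC(C)(C)[Si](C)(C)O[C@H]1C=C(Br)[C@@H]2OC(=O)O[C@@H]2[C@H]1C(C)C | intermediate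
16 | (3aR,4S,5R,7aR)-7-bromo-5-hydroxy-4-isopropyl-3a,4,5,7a-tetrahydro-1,3-benzodioxol-2-one | O[C@H]1C=C(Br)[C@@H]2OC(=O)O[C@@H]2[C@H]1C(C)C | intermediate
17 | tigloyl chloride, (2E)-2-methylbut-2-enoyl chloride | C/C=C(\C)C(=O)Cl | starting material
18 | (3aR,4S,5R,7aR)-7-bromo-4-isopropyl-2-oxo-3a,4,5,7a-tetrahydro-1,3-benzodioxol-5-yl (2E)-2-methylbut-2-enoate | C/C=C(\C)C(=O)O[C@H]1C=C(Br)[C@@H]2OC(=O)O[C@@H]2[C@H]1C(C)C | intermediate
19 | (1R,4R,5R,6R)-3-bromo-4,5-dihydroxy-6-isopropylcyclohex-2-en-1-yl (2E)-2-methylbut-2-enoate | C/C=C(\C)C(=O)O[C@H]1C=C(Br)[C@H](O)[C@H](O)[C@H]1C(C)C | intermediate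
20 | (1R,5R,6R)-3-bromo-5-hydroxy-6-isopropyl-4-oxocyclohex-2-en-1-yl (2E)-2-methylbut-2-enoate | C/C=C(\C)C(=O)O[C@H]1C=C(Br)C(=O)[C@H](O)[C@H]1C(C)C | intermediate
21 | (tributylstannyl)methanol | CCCC[Sn](CCCC)(CCCC)CO | starting material
22 | (1S,5R,6R)-5-hydroxy-3-(hydroxymethyl)-6-isopropyl-4-oxocyclohex-2-en-1-yl (2E)-2-methylbut-2-enoate | C/C=C(\C)C(=O)O[C@H]1C=C(CO)C(=O)[C@H](O)[C@H]1C(C)C | intermediate
23 | (1S,5R,6R)-5-hydroxy-6-isopropyl-3-({[(2E)-2-methylbut-2-enoyl]oxy}methyl)-4-oxocyclohex-2-en-1-yl (2E)-2-methylbut-2-enoate | C/C=C(\C)C(=O)O[C@H]1C=C(COC(=O)/C(C)=C/C)C(=O)[C@H](O)[C@H]1C(C)C | target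

Total step count: 14. Longest linear sequence: 14 steps (furfural to 23); 2, 10, 17 and 21 are bought.

**Steps most likely to fail**

1. Step 7. Carbene addition may be sluggish on an alkene that is deactivated by two allylic C–O bonds and shielded on both faces, and the long exposure to the basic two-phase medium may then hydrolyse the tert-butyl carbonate. The fallback sets out from 6 and returns at 12, and carries the oxygen trans to isopropyl as a base-stable silyl ether through the cyclopropanation. 6 is silylated (TESCl, imidazole) to the triethylsilyl ether F1, reduced as in step 5 to the allylic alcohol F2 and silylated (TBSCl, imidazole) to the bis-silyl ether F3. Dibromocarbene is then added under anhydrous conditions that these ethers tolerate (CHBr3, KOtBu, pentane, −10 °C) to give the dibromocyclopropane F4. The more labile triethylsilyl group is removed (PPTS, MeOH, 0 °C) to the cyclopropyl carbinol F5, which is acylated with Boc2O/DMAP to 12.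

2. Step 8. Ionisation may be slow because the allyl cation carries bromine and two β-oxygen substituents; in addition, the triflic acid set free may strip the silyl ether, or the cation may lose a proton before the carbonate closes.

3. Step 12. MnO2 may oxidise the 2-bromoallylic alcohol only slowly, and glycol cleavage of the cis-diol or oxidation of the second hydroxyl may then compete. The fallback sets out from 19 and returns at 20, and uses tin-acetal-directed oxidation. 19 is converted with Bu2SnO (toluene, reflux, water removed) into the dibutylstannylene acetal F6, which is brominolysed (Br2, CH2Cl2, 4 Å sieves, 0 °C). Tin acetals of cis-diols are oxidised at the pseudo-axial oxygen, here the allylic one pushed axial by A(1,2) strain with the vinylic bromine, so the same hydroxy-enone 20 should result.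

**Further compounds**
F1 | step 7 | (4S,5R)-5-isopropyl-4-[(triethylsilyl)oxy]cyclopent-2-en-1-one | O=C1C=C[C@H](O[Si](CC)(CC)CC)[C@H]1C(C)C
F2 | step 7 | (1S,4S,5S)-5-isopropyl-4-[(triethylsilyl)oxy]cyclopent-2-en-1-ol (OH cis to isopropyl) | O[C@H]1C=C[C@H](O[Si](CC)(CC)CC)[C@H]1C(C)C
F3 | step 7 | tert-butyldimethylsilyl ether of F2 (OTBS cis and OTES trans to isopropyl) | CC(C)(C)[Si](C)(C)O[C@H]1C=C[C@H](O[Si](CC)(CC)CC)[C@H]1C(C)C
F4 | step 7 | 6,6-dibromo-4-[(tert-butyldimethylsilyl)oxy]-3-isopropyl-2-[(triethylsilyl)oxy]bicyclo[3.1.0]hexane (cyclopropane anti to OTBS and isopropyl, configurations as in 12) | CC(C)(C)[Si](C)(C)O[C@H]1[C@H]2[C@H](C2(Br)Br)[C@H](O[Si](CC)(CC)CC)[C@H]1C(C)C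
F5 | step 7 | (1S,2R,3R,4R,5R)-6,6-dibromo-4-[(tert-butyldimethylsilyl)oxy]-3-isopropylbicyclo[3.1.0]hexan-2-ol | CC(C)(C)[Si](C)(C)O[C@H]1[C@H]2[C@H](C2(Br)Br)[C@H](O)[C@H]1C(C)C
F6 | step 12 | (3aR,4S,5R,7aR)-7-bromo-2,2-dibutyl-4-isopropyl-3a,4,5,7a-tetrahydro-1,3,2-benzodioxastannol-5-yl (2E)-2-methylbut-2-enoate | C/C=C(\C)C(=O)O[C@H]1C=C(Br)[C@@H]2O[Sn](CCCC)(CCCC)O[C@@H]2[C@H]1C(C)C
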